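**Retrosynthetic overview**

1. Target 28 ⇐ PMB removal from 27 ⇐ esterification of the C8 allylic alcohol 21 with (2R,3R)-epoxyangelic acid 25 (Sharpless route from methyl angelate).
2. 21 ⇐ ten-membered (3Z,6Z)-dienone 17 by chelation-controlled C8 reduction and lactone α-methylenation.
3. Key disconnection: 17 ⇐ cis-fused bicyclic hydroxy mesylate 16 by Grob fragmentation of the C3–C8 ring-fusion bond, a four-carbon ring expansion (six → ten) that creates the C3=C4 Z-alkene.
4. 16 ⇐ ring A closed by metathesis (fixes C6=C7 as cis) on ring-B ketone 13 after isopropenyl addition; C9–O by epoxide opening; C10 and the lactone by anti opening of an oxa-bridge with an acetal Grignard reagent.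
5. Ring B ⇐ furan + methacrolein Diels–Alder adduct 3 (C1, C8, quaternary C3); C4 by allylboration. Ring order: ring B (oxa-bridged) → γ-lactone → ring A → ten-membered ring.

Labels used for every compound: C1 = lactone O–CH; C2 = CH2; C3 = C(CH3); C4; C5; C6; C7 = C(CH3); C8 = CH–O(acyl); C9 = CH–OH; C10 = CH bonded to C11; C11, C12, C13 = lactone α-carbon, carbonyl, exocyclic CH2. β = face of the C10–C11 bond, α = face of the C1–O bond. Ring B = C1, C2, C3, C8, C9, C10; ring A = C3–C8.

Assumption: the sense of induction of the new step 1 is not known; the (S)-catalyst is written, and its mirror image is used if the adduct proves to be the enantiomer of 3.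

**Route**

Step 1
Reactants: 1 furan; 2 methacrolein
Product: 3 (1R,2S,4R)-2-methyl-7-oxabicyclo[2.2.1]hept-5-ene-2-carbaldehyde (exo-CHO, endo-CH3)
Conditions: (S)-B-(o-tolyl)oxazaborolidinium triflimide (from the (S)-diphenylprolinol-derived oxazaborolidine and Tf2NH, 10 mol%), furan (5 equiv), CH2Cl2, −78 °C; used cold
Reagents that add atoms: none
Why: Proposed new method: the cationic chiral boron Lewis acid binds the formyl oxygen of s-trans methacrolein (formyl C–H···O contact to the catalyst) and blocks one enal face, furan adds to the open face with CHO exo as α-substituted acroleins do, and −78 °C keeps the reversible furan adduct under kinetic control, so C1, C8 and the quaternary C3 are set in one ring-forming step; the closest known reaction type is the oxazaborolidine-catalysed Diels–Alder of furan with 2-haloacroleins and of cyclopentadiene with methacrolein.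

Step 2
Reactants: 3 aldehyde; 4 allylmagnesium bromide
Product: 5 (R)-1-[(1R,2R,4R)-2-methyl-7-oxabicyclo[2.2.1]hept-5-en-2-yl]but-3-en-1-ol
Conditions: (+)-Ipc2BOMe, 4, Et2O, −78 °C; then 3, −78 °C; NaOH, H2O2, 0 °C
Reagents that add atoms: none
Why: Brown asymmetric allylboration through a chair Zimmerman–Traxler transition state delivers allyl under reagent control to the Re face of the aldehyde, setting C4 as R, the configuration that later places the leaving group trans to the C3 methyl on ring A.

Step 3
Reactants: 5 homoallylic alcohol; 6 (1,3-dioxolan-2-ylmethyl)magnesium bromide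
Product: 7 ring-opened diol acetal (C1–OH α, C10 side chain β, C8=C9)
Conditions: CuCl (10 mol%), PPh3 (10 mol%), 6 (3.5 equiv), Et2O/THF, 0 °C to rt
Reagents that add atoms: none
Why: Copper-catalysed anti-SN2′ ring opening of a 7-oxanorbornene with a Grignard reagent: the organocopper attacks the endo face anti to the bridging oxygen at C10 (C9 is shielded by the endo C3 methyl), the C8–O bond breaks and the alkene moves to C8=C9, so the new C10–C11 bond is β and trans to the C1 hydroxyl.

Step 4
Reactants: 7 diol acetal
Product: 9 trans-fused γ-lactone with free C4–OH, via lactol 8 (not isolated)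
Conditions: 1 M HCl, THF, rt; then TEMPO (10 mol%), PhI(OAc)2, CH2Cl2, rt
Reagents that add atoms: water, O
Why: Acetal hydrolysis gives the γ-hydroxy aldehyde, which closes to the lactol, and oxoammonium (TEMPO) oxidation converts lactols much faster than the hindered secondary C4 alcohol, so the lactone forms with C1 and C10 untouched.

Step 5
Reactants: 9 hydroxy lactone
Product: 10 C4 mesylate
Conditions: MsCl, Et3N, CH2Cl2, 0 °C
Reagents that add atoms: methanesulfonyl chloride, CS(=O)(=O)Cl
Why: Sulfene-type mesylation proceeds with retention, and the neopentyl position makes the mesylate inert to substitution, so it acts as protecting group until it becomes the leaving group in step 10.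

Step 6
Reactants: 10 mesylate lactone
Product: 12 8α-hydroxy-9β-(4-methoxybenzyloxy) lactone, via epoxide 11 (not isolated)
Conditions: DMDO, acetone, −20 °C; evaporate; 4-MeOC6H4CH2OH (5 equiv), Yb(OTf)3 (10 mol%), CH2Cl2, 0 °C
Reagents that add atoms: dimethyldioxirane, CC1(C)OO1; 4-methoxybenzyl alcohol, COc1ccc(CO)cc1
Why: Epoxidation of the ring alkene (more electron-rich than the terminal one) occurs on the α face, anti to the pseudoaxial C3 methyl and the C10 side chain, and Lewis-acid alcoholysis then follows the Fürst–Plattner trans-diaxial rule at C9 (C8 is neopentyl), giving C9–OPMB β by inversion and C8–OH α.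

Step 7
Reactants: 12 alcohol
Product: 13 C8 ketone
Conditions: Dess–Martin periodinane, CH2Cl2, rt
Reagents that add atoms: none
Why: Dess–Martin oxidation is neutral, so the axial α-alkoxy stereocentre C9 is not epimerised.

Step 8
Reactants: 13 ketone; 14 isopropenylmagnesium bromide
Product: 15 tertiary alcohol (8β-OH, 8α-isopropenyl)
Conditions: CeCl3 (3 equiv), 14 (3 equiv), THF, −78 °C; NH4Cl aq. at −78 °C
Reagents that add atoms: none
Why: Organocerium 1,2-addition (Imamoto) suppresses enolisation and spares the lactone, and attack comes from the axial α face because the β face is blocked by the axial C3 methyl and C9–OPMB, placing isopropenyl cis to the C4 side chain and the OH cis to the C3 methyl.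

Step 9
Reactants: 15 diene
Product: 16 cis-fused bicyclic hydroxy mesylate (ring A cyclohexene, C6=C7)
Conditions: second-generation Grubbs catalyst (5 mol%), CH2Cl2, 40 °C
Reagents that add atoms: none
Why: Ring-closing metathesis of the isopropenyl and allyl groups closes six-membered ring A, so the new trisubstituted C6=C7 bond is necessarily cis (later Z) and the ring fusion is cis.

Step 10
Reactants: 16 bicyclic hydroxy mesylate
Product: 17 ten-membered (3Z,6Z)-dien-8-one
Conditions: KOtBu (1.5 equiv), THF, −20 to 0 °C
Reagents that add atoms: none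
Why: Grob (Wharton) fragmentation: the C8 alkoxide pushes, the C3–C8 bond is anti-periplanar to the equatorial C4–OMs and breaks in concert to give the C8 ketone and C3=C4, and because C2 is axial on ring A in this cis-fused system it ends cis to C5 (Z), expanding ring B from six to ten members.

Step 11
Reactants: 17 dienone
Product: 18 8β-alcohol (8R)
Conditions: Zn(BH4)2, Et2O, −30 °C
Reagents that add atoms: none
Why: Chelation-controlled (Cram chelate) 1,2-reduction: zinc bridges the C8 carbonyl and the C9 PMB ether and hydride adds from the face opposite C10, giving the anti (erythro) C8/C9 pattern.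

Step 12
Reactants: 18 lactone alcohol
Product: 21 α-methylene lactone, via Mannich base 19 (not isolated), via methiodide 20 (not isolated)
Conditions: LiN(iPr)2 (2.2 equiv), THF, −78 °C; CH2=NMe2+ I−, −78 °C to rt; then MeI, MeOH, rt; then NaHCO3 aq., CH2Cl2
Reagents that add atoms: N,N-dimethylmethyleneiminium iodide, C=[N+](C)C.[I-]
Why: Mannich reaction of the lactone enolate with Eschenmoser's salt, N-methylation and E1cB elimination install the exocyclic methylene without touching C1 or C10.

Step 13
Reactants: 22 methyl angelate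
Product: 23 (Z)-2-methylbut-2-en-1-ol
Conditions: iBu2AlH (2.2 equiv), CH2Cl2, −78 °C
Reagents that add atoms: none
Why: Hydride reduction of the ester to the allylic alcohol keeps the Z geometry.

Step 14
Reactants: 23 allylic alcohol
Product: 24 [(2S,3R)-2,3-dimethyloxiran-2-yl]methanol
Conditions: Ti(OiPr)4 (10 mol%), L-(+)-diethyl tartrate (12 mol%), tBuOOH, 4 Å MS, CH2Cl2, −20 °C
Reagents that add atoms: tert-butyl hydroperoxide, CC(C)(C)OO
Why: Sharpless asymmetric epoxidation: with L-(+)-tartrate oxygen is delivered to the bottom face (CH2OH drawn lower right), setting both epoxide centres.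

Step 15
Reactants: 24 epoxy alcohol
Product: 25 (2R,3R)-2,3-dimethyloxirane-2-carboxylic acid
Conditions: RuCl3 (2 mol%), NaIO4 (3 equiv), MeCN/EtOAc/H2O, 0 °C to rt
Reagents that add atoms: water, O
Why: Catalytic RuO4 oxidation takes the primary alcohol to the acid without opening the epoxide; the centres are unchanged (the C2 descriptor changes only by priority).

Step 16
Reactants: 21 allylic alcohol; 25 epoxy acid
Product: 27 9-O-PMB ether of the target, via mixed anhydride 26 (not isolated)
Conditions: 25, 2,4,6-Cl3C6H2COCl, Et3N, PhMe, rt; then 21, DMAP, rt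
Reagents that add atoms: none
Why: Yamaguchi esterification acylates the only free hydroxyl (C8) with retention at C8 and at the epoxide centres.

Step 17
Reactants: 27 PMB ether
Product: 28 target CNP0108157.1
Conditions: DDQ, CH2Cl2/pH 7 buffer, 0 °C
Reagents that add atoms: none
Why: Oxidative PMB cleavage (benzylic hydride abstraction, then hydrolysis of the hemiacetal) frees the C9 hydroxyl under neutral conditions that spare the epoxy ester, the methylene lactone and the skipped diene.

**Compound list**

1 | furan | c1ccoc1 | starting material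
2 | methacrolein | CC(=C)C=O | starting material
3 | (1R,2S,4R)-2-methyl-7-oxabicyclo[2.2.1]hept-5-ene-2-carbaldehyde, exo-CHO (route labels: bridgeheads C8 and C1, quaternary C3, CHO = C4) | O=C[C@@]1(C)C[C@@H]2C=C[C@H]1O2 | intermediate
4 | allylmagnesium bromide | C=CC[Mg]Br | starting material
5 | (R)-1-[(1R,2R,4R)-2-methyl-7-oxabicyclo[2.2.1]hept-5-en-2-yl]but-3-en-1-ol | C=CC[C@@H](O)[C@@]1(C)C[C@@H]2C=C[C@H]1O2 | intermediate
6 | (1,3-dioxolan-2-ylmethyl)magnesium bromide | Br[Mg]CC1OCCO1 | starting material
7 | ring-B cyclohexene (C8=C9): C1–OH α, C10 β-(1,3-dioxolan-2-ylmethyl) trans to it, C3 β-CH3 and α-[(R)-1-hydroxybut-3-enyl] | C1COC(O1)C[C@@H]2C=C[C@@](C)([C@H](O)CC=C)C[C@H]2O | intermediate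
8 | trans-fused lactol (C12 hemiacetal) of 7 | OC1C[C@@H]2C=C[C@@](C)([C@H](O)CC=C)C[C@H]2O1 | intermediate (not isolated)
9 | trans-fused γ-lactone (O on C1 α, C11 on C10 β) on ring-B cyclohexene (C8=C9), C3 β-CH3, α-[(R)-1-hydroxybut-3-enyl] | C1C(=O)O[C@@H]2C[C@](C)([C@H](O)CC=C)C=C[C@@H]12 | intermediate
10 | C4 methanesulfonate of 9 | C1C(=O)O[C@@H]2C[C@](C)([C@H](OS(C)(=O)=O)CC=C)C=C[C@@H]12 | intermediate
11 | 8α,9α-epoxide of 10 | C1C(=O)O[C@@H]2C[C@](C)([C@H](OS(C)(=O)=O)CC=C)[C@@H]3O[C@@H]3[C@@H]12 | intermediate (not isolated)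
12 | 8α-hydroxy-9β-(4-methoxybenzyloxy) lactone mesylate | C1C(=O)O[C@@H]2C[C@](C)([C@H](OS(C)(=O)=O)CC=C)[C@H](O)[C@@H](OCc3ccc(OC)cc3)[C@@H]12 | intermediate
13 | 8-oxo-9β-(4-methoxybenzyloxy) lactone mesylate | C1C(=O)O[C@@H]2C[C@](C)([C@H](OS(C)(=O)=O)CC=C)C(=O)[C@@H](OCc3ccc(OC)cc3)[C@@H]12 | intermediate
14 | isopropenylmagnesium bromide | CC(=C)[Mg]Br | starting material
15 | C8 tertiary alcohol: 8β-OH, 8α-isopropenyl, 9β-OPMB, C4 mesylate, allyl on C5 | C1C(=O)O[C@@H]2C[C@](C)([C@H](OS(C)(=O)=O)CC=C)[C@](O)(C(C)=C)[C@@H](OCc3ccc(OC)cc3)[C@@H]12 | intermediate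
16 | cis-fused bicyclic hydroxy mesylate: ring A cyclohexene (C6=C7, 7-CH3); 8β-OH cis to 3β-CH3; C4–OMs trans to 3-CH3 (equatorial on ring A); lactone and 9β-OPMB as before | C1C(=O)O[C@@H]2C[C@]3(C)[C@H](OS(C)(=O)=O)CC=C(C)[C@]3(O)[C@@H](OCc4ccc(OC)cc4)[C@@H]12 | intermediate
17 | (3Z,6Z)-3,7-dimethylcyclodeca-3,6-dien-8-one fused at C1/C10 to the trans γ-lactone, 9β-OPMB | C1C(=O)O[C@@H]2C/C(C)=C\C/C=C(/C)C(=O)[C@@H](OCc3ccc(OC)cc3)[C@@H]12 | intermediate
18 | 8β-alcohol (8R) of 17 | C1C(=O)O[C@@H]2C/C(C)=C\C/C=C(/C)[C@@H](O)[C@@H](OCc3ccc(OC)cc3)[C@@H]12 | intermediate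
19 | 11-(dimethylaminomethyl) lactone (C11 epimers) | CN(C)CC1C(=O)O[C@@H]2C/C(C)=C\C/C=C(/C)[C@@H](O)[C@@H](OCc3ccc(OC)cc3)[C@@H]12 | intermediate (not isolated)
20 | trimethylammonium iodide of 19 | C[N+](C)(C)CC1C(=O)O[C@@H]2C/C(C)=C\C/C=C(/C)[C@@H](O)[C@@H](OCc3ccc(OC)cc3)[C@@H]12.[I-] | intermediate (not isolated)
21 | α-methylene lactone with 8β-OH and 9β-OPMB | C=C1C(=O)O[C@@H]2C/C(C)=C\C/C=C(/C)[C@@H](O)[C@@H](OCc3ccc(OC)cc3)[C@@H]12 | intermediate
22 | methyl angelate, methyl (Z)-2-methylbut-2-enoate | C/C=C(/C)C(=O)OC | starting material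
23 | (Z)-2-methylbut-2-en-1-ol | C/C=C(/C)CO | intermediate
24 | [(2S,3R)-2,3-dimethyloxiran-2-yl]methanol | OC[C@]1(C)O[C@@H]1C | intermediate
25 | (2R,3R)-2,3-dimethyloxirane-2-carboxylic acid | OC(=O)[C@]1(C)O[C@@H]1C | intermediate
26 | mixed anhydride of 25 with 2,4,6-trichlorobenzoic acid | O=C(OC(=O)c1c(Cl)cc(Cl)cc1Cl)[C@]2(C)O[C@@H]2C | intermediate (not isolated)
27 | 9-O-(4-methoxybenzyl) ether of the target | C=C1C(=O)O[C@@H]2C/C(C)=C\C/C=C(/C)[C@@H](OC(=O)[C@]3(C)O[C@@H]3C)[C@@H](OCc4ccc(OC)cc4)[C@@H]12 | intermediate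
28 | CNP0108157.1: (1R,8R,9S,10R; 3Z,6Z) ten-membered diene, trans α-methylene-γ-lactone at C1/C10, 9-OH, 8-O-[(2R,3R)-epoxyangeloyl] | C=C1C(=O)O[C@@H]2C/C(C)=C\C/C=C(/C)[C@@H](OC(=O)[C@]3(C)O[C@@H]3C)[C@@H](O)[C@@H]12 | target

**Step count and risks**

Total steps: 17 (14 in the main line, 3 for acid 25). Longest linear sequence: 14 (steps 1–12, 16, 17).

The three steps most likely to fail:

The asymmetric Diels–Alder (step 1) is the proposed new reaction; conversion, exo selectivity, ee and the sense of induction are all untested for this diene/dienophile pair. The fallback uses known chemistry, sets out from 1 and 2 and comes back at 5. BF3·OEt2 at −40 °C gives the racemic exo adduct, that is 3 together with its mirror image (1S,2R,4S)-2-methyl-7-oxabicyclo[2.2.1]hept-5-ene-2-carbaldehyde F1. The reagent-controlled allylboration of step 2 then converts the racemate into 5 and the diastereomeric alcohol (R)-1-[(1S,2S,4S)-2-methyl-7-oxabicyclo[2.2.1]hept-5-en-2-yl]but-3-en-1-ol F2, which are separated by chromatography. This replaces asymmetric catalysis by a resolution.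

The epoxidation/alcoholysis (step 6) may fail on chemoselectivity against the terminal alkene, or at the opening at C9, which puts the new ether 1,3-diaxial to the C3 methyl. The fallback sets out from 10 and comes back at 12. After the same epoxidation to 11, dilute HClO4 in THF/H2O opens the epoxide with water to the trans-diaxial 8α,9β-diol F3. The less hindered C9 hydroxyl is then etherified with 4-methoxybenzyl trichloroacetimidate and catalytic La(OTf)3 to give 12.

The Grob ring expansion (step 10) may fail if the cis-fused system cannot hold the C4 mesylate anti-periplanar to the C3–C8 bond, or if base isomerises the skipped dienone. The fallback sets out from 15 and comes back at 17. KOtBu fragments 15 itself in the open-chain mode (same anti-periplanar requirement, same Z outcome) to the ring-B-opened trienone F4 (C8 isopropenyl ketone, Z-C3=C4, terminal vinyl on C5). Ring-closing metathesis of F4 at high dilution with second-generation Grubbs catalyst then closes the ten-membered ring at C6=C7 to give 17.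

Further compounds
F1 | step 1 | (1S,2R,4S)-2-methyl-7-oxabicyclo[2.2.1]hept-5-ene-2-carbaldehyde (mirror image of 3) | O=C[C@]1(C)C[C@H]2C=C[C@@H]1O2
F2 | step 1 | (R)-1-[(1S,2S,4S)-2-methyl-7-oxabicyclo[2.2.1]hept-5-en-2-yl]but-3-en-1-ol | C=CC[C@@H](O)[C@]1(C)C[C@H]2C=C[C@@H]1O2
F3 | step 6 | 8α,9β-diol lactone mesylate | C1C(=O)O[C@@H]2C[C@](C)([C@H](OS(C)(=O)=O)CC=C)[C@H](O)[C@@H](O)[C@@H]12
F4 | step 10 | ring-B-opened trienone (C8 isopropenyl ketone, 9-OPMB, Z-C3=C4, terminal vinyl) | C1C(=O)O[C@H](C/C(C)=C\CC=C)[C@H]1[C@H](OCc2ccc(OC)cc2)C(=O)C(C)=C
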